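Nobody has the constants of this flask on the board yet, so the examination starts from what the readings of the violet run can give.

| flask | substrate | partner | remark | time |
|---|---|---|---|---|
| violet | 0.020 M | 0.030 M | the very flask that is asked about, followed so far |  |
| flask | 0.020 M | 0.0300 M |  | 3.0 h |

violet run (percent of the substrate charged)

| time / min | substrate / % | single product / % | double product / % |
|---|---|---|---|
| 1.00 | 79.0 | 6.1 | 0.8 |
| 2.00 | 69.8 | 8.6 | 1.2 |
| 2.50 | 67.1 | 8.3 | 1.2 |
| 4.00 | 62.8 | 9.5 | 1.4 |
| 6.00 | 60.7 | 10.8 | 1.5 |
| 10.0 | 59.4 | 9.8 | 1.8 |
| 15.0 | 59.3 | 11.0 | 1.6 |

(standard deviation of a reading: 0.5 percentage points)

- what was read earlier has a scatter of 0.5 percentage points, one standard deviation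
- steps under discussion: partner + double product -> triple product + released group; substrate + partner -> single product + released group; partner + single product -> double product + released group; partner -> decomposed reagent; substrate <-> dormant form

* amount of substrate at 3.0 h, in percent of the substrate charged
* amount of single product at 3.0 h, in percent of the substrate charged
* amount of double product at 3.0 h, in percent of the substrate charged
* amount of triple product at 3.0 h, in percent of the substrate charged

The steps under discussion: substrate and partner give single product, partner and single product give double product, partner and double product give triple product, each freeing released group; partner decomposes; substrate exchanges with its dormant form.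

*Does the violet flask still react?* Not that its substrate shows: substrate reads 59.4% at 10.0 min and 59.3% at 15.0 min, a change inside the scatter of 0.5 percentage points.

*Did the products use up the partner?* I count the partner each product holds: one per single product, two per double product. At the last reading that is 9.47% of the partner charged, with triple product unread.

*So where is the rest?* If the stop means the partner has left, the rest went to decomposed reagent. I therefore carry the logarithm of decomposed partner per productive partner, a selectivity factor in powers of ten, the partner exponent, here a reading from one scattered row of the violet run: 0.981.

*Why might it carry over to another charge of partner?* Partner enters the decomposition and each product-forming rate to the first power, so at given concentrations of substrate and its products it cancels from their ratio. That is my reckoning; it gives the exponent, not the amounts.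

*And the amounts at the asked time?* The forecast says 59.3% substrate, 10.7% single product, 1.7% double product and 0.1% triple product, on the ground that the partner “must have decomposed within a few minutes”.

The flask gives 59.0% substrate, 10.2% single product, 1.63% double product and 0.126% triple product, and the forecast stands within its margins.

    partner + double product → triple product + released group (k = 5.53 M⁻¹ min⁻¹)
    substrate + partner → single product + released group (k = 3.82 M⁻¹ min⁻¹)
    partner + single product → double product + released group (k = 7.83 M⁻¹ min⁻¹)
    partner → decomposed reagent (k = 0.707 min⁻¹)
    substrate ⇌ dormant form (K = 0.492, k = 0.174 min⁻¹)

At the start of this flask, partner goes to decomposed reagent 9.3 times as fast as into single product, and its half-life by decomposition, 0.98 min, is shorter than the 3.0 min that single product has by the step to double product alone with the other concentrations as charged. At 3.00 h this flask holds 0% of its partner, with 0.0272 M decomposed reagent and 0.00276 M released group, an exponent of 0.994. For the neighbour charged with 0.12 M of partner, 0.981 gives 0.0114 M released group; that flask holds 0.0124 M, an exponent of 0.937, and 13.3% double product.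

The data were computed for substances that don't exist; noise was put on by code.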